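## The problem

Target 48 is a linear tetramer of guaiacylpropane units: a tetrahydrofuran carries a 4-hydroxy-3-methoxybenzyl group at C4, a hydroxymethyl group at C3 and, at C2, the C5 position of a trans-2-aryl-3-(hydroxymethyl)-7-methoxy-2,3-dihydrobenzofuran (the inner ring), whose C2 in turn carries C5 of a second dihydrobenzofuran of the same kind (the outer ring) that ends in a 4-hydroxy-3-methoxyphenyl group. Seven stereocentres have to be set: (2S,3R) in the outer ring, (2R,3S) in the inner ring and (2R,3R,4R) in the tetrahydrofuran, whose three substituents are all cis. The two dihydrobenzofurans are both trans but of opposite absolute sense, so one reagent-controlled method used in its two mirror-image forms can serve both. Within each, C3 is a robust all-carbon centre that can dictate C2, because C2 is a benzylic ether carbon that ionises easily. That lability is also the main hazard: the C2–O bonds of both dihydrobenzofurans, and above all the contra-thermodynamic C2–O bond of the all-cis tetrahydrofuran, can open under protic or Lewis acid. Acid must therefore be confined to the points where equilibration is wanted, the last deprotection must be non-acidic, and the phenols and primary alcohols must be masked during the organometallic steps. The enabling feature is that C2 of the outer ring lies para to the phenolic oxygen of the terminal guaiacyl ring and is tethered through C3 and C3a to the oxygen O1 on C7a. Loss of a benzylic hydroxyl at C2 gives a planar para-quinone methide that O1 can capture in a five-membered closure trans to the hydroxymethyl group at C3.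

## Retrosynthesis

**Tetrahydrofuran C2.** Target 48 is taken back to its pentakis-silyl ether 47 (five O–Si bonds), so that the last step uses buffered fluoride and no acid. In 47 the C2–H bond of the tetrahydrofuran is cut to give lactol 45, and then the C2–aryl bond, which leads to aryl bromide 28 and the cis-lactone 43. The neighbouring cut, O1–C2 by cationic closure of a triol, would give the more stable 2,3-trans ring. Hydride delivery to the oxocarbenium ion 46, anti to the C3 and C4 substituents that sit on one face, gives the all-cis ring. The cut is convergent: 28 holds four stereocentres and 43 two. The forward steps ask for mono-addition of an aryllithium to a lactone and for a Lewis-acid reduction cold enough to spare the benzylic ethers.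

**Cis-lactone 43.** Any electrophile enters a 4-substituted butyrolactone enolate trans to the C4 substituent, so the last bond made at C3 has to be C–H. Lactone 43 is therefore derived from its trans epimer 41 by kinetic protonation of enolate 42. Epimer 41 comes from alcohol 40 and, by cutting the C3–CH2O bond (a one-carbon aldol), from the monosubstituted lactone 38. Lactone 38 is cut at the C3–C4 bond through hydroxy ester 37 and imide 36 to acyl oxazolidinone 33 and tert-butyl bromoacetate 34, an auxiliary-controlled alkylation. Imide 33 comes from acid 31, that is from 3-(4-hydroxy-3-methoxyphenyl)propanoic acid 29 and (S)-4-benzyloxazolidin-2-one 7.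

**Inner ring.** Bromide 28 is the tris-silyl ether of triol 27. Cutting O1–C2 of the inner ring leads to diol 25, in which the benzylic carbon is para to O1 of the outer ring and can be ionised to cation 26. Cutting the future C2–C3 bond of 25 (via 24 and 23) gives aldehyde 19 and the (R)-auxiliary imide 21, an Evans syn-aldol. Against a convergent annulation this costs steps, but it puts the inner C3 under reagent control, which the remote outer stereocentres could not provide.

**Bromide as a latent carbanion.** Aldehyde 19 is cut at its formyl carbon to the aryllithium 18 of bromide 17, the bis-silyl ether of 16. The bromine is carried from the first step and is used twice, as the formyl precursor here and as the aryllithium 44 in the coupling with 43.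

**Key disconnection.** In 16 the O1–C2 bond of the outer ring is cut to give bisphenolic diol 14. The para-hydroxyl lets C2 become planar in quinone methide 15, so the configuration of the carbinol in 14 is irrelevant and only C3 has to be made selectively. The forward reaction must ionise only the benzylic hydroxyl and must close trans.

**Outer C2–C3 bond.** Diol 14 comes from the silylated diol 13 and from aldol adduct 12, which is cut between the two future ring carbons into the (S)-auxiliary imide 8 and silylated vanillin 10 (from vanillin 9). The boron aldol fixes the carbon that becomes C3.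

**Arylacetic acid.** Imides 8 and 21 are the derivatives of one acid, 5, with the two enantiomeric auxiliaries. The acid is activated once, as its mixed pivalic anhydride 6, and the batch is divided between (S)-4-benzyloxazolidin-2-one 7 and (R)-4-benzyloxazolidin-2-one 20. Acid 5 is reached by one-carbon homologation (via 4 and enol ether 3) of the silyl ether 2 of commercial 5-bromo-2-hydroxy-3-methoxybenzaldehyde 1.

## Roads not taken

**Alternative 1:** The inner ring is cut at both C2–O1 and C2–C3. C2 would come from the benzylic thiolanium salt A2 of the outer unit, and the four-atom partner would be the ortho-quinone methide released from the phenolic sulfone A3. With Cs2CO3 the ylide carbon adds to the methide carbon and the phenoxide then displaces thiolane, giving A1, which is the same compound as 28. The merits are real: two bonds and the ring form in one convergent step, trans selectivity follows from the anti displacement, and steps 12 to 18 of the chosen route would shrink to about four. The weak points for this target are these: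
- The ortho-quinone methide is planar at the future C3, thiolane is achiral, and the only stereocentres present sit far away in the outer ring. A1 would therefore form together with its inner-ring (2S,3R) diastereomer in comparable amounts, and the two would be hard to separate.
- A2 is a benzylic sulfonium salt para to an ether oxygen, so it is prone to solvolysis.
- The methide carbon carries a silyloxymethyl group and could tautomerise to a styrene.

Alternative 1 is the shorter road. The chosen plan sets against it auxiliary control of the inner C3 and intermediates that are diastereomers of their impurities.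

**Alternative 2:** The inner ring is cut at C3–C3a together with the C–O bond of its hydroxymethyl group. The precursor is the aryl iodide A5, an allylic and benzylic aryl ether that already holds the inner C2. Bu3SnH would generate the aryl radical, which closes 5-exo onto the vinyl group; 2,2,6,6-tetramethylpiperidin-1-oxyl traps the primary radical to give A4. Cleavage of the N–O bond and of the dioxolane would follow. The closure runs under neutral conditions, so no acid meets the outer ring, which is an advantage over step 17 of the chosen route. The 2-aryl group should also steer the new C3 substituent trans. Against this: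
- A5 needs a single enantiomer of a doubly activated secondary ether made from a hindered 2-iodo-6-methoxyphenol, an etherification that tends towards ionisation and allylic transposition.
- The tin hydride and the nitroxide consume each other and compete for the primary radical.
- Two unmasking steps are added.

The chosen plan creates its stereocentres by more dependable reactions and in no more steps.

**Alternative 3:** The outer ring is cut at C2–C3. The aryldiazoacetate A7 and dirhodium tetrakis[N-phthaloyl-(R)-tert-leucinate], Rh2(R-PTTL)4, would give a carbenoid that inserts into the benzylic C–H bond of the ortho arylmethyl ether. Base would then epimerise C3 to the trans ester A6, which is reduced to the alcohol. The stereocentres come from a catalyst instead of a stoichiometric auxiliary, and this reaction type is established for 2-aryl-2,3-dihydrobenzofuran-3-carboxylates. For the outer ring alone it is probably two or three steps shorter than steps 1 to 11, and in that respect it is the better road. Its weak points are these: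
- Enantiopurity is limited by the catalyst, here with an ether oxygen flanked by a methoxy group.
- The epimerisation base threatens the aryl silyl ether.
- Repeating the method for the inner ring means diazo transfer and carbenoid chemistry on a substrate that already contains the sensitive outer ring.

The chosen plan sets against it stereochemical purity secured through separable auxiliary diastereomers, C2 set by thermodynamics without a reagent, cheap reagents, and one sequence that serves both rings by exchanging 7 for 20.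

Key step: step 10

## Assumptions and abbreviations

Assumption: the aldol-derived intermediates 12–14 and 23–25 are drawn with the carbinol configuration of the Evans syn adduct; this centre is erased on cyclisation, so its epimer would serve equally.

Abbreviations:
- TBS = tert-butyldimethylsilyl; TBSO = tert-butyldimethylsilyloxy.
- TBAF = tetrabutylammonium fluoride, Bu4NF.
- LDA = lithium diisopropylamide, LiN(iPr)2.
- NaHMDS = NaN(SiMe3)2.
- Bu2BOTf = dibutylboron triflate.
- PivCl = pivaloyl chloride.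
- "Outer unit" U = (2S,3R)-7-methoxy-2-[3-methoxy-4-(TBSO)phenyl]-3-[(TBSO)methyl]-2,3-dihydro-1-benzofuran-5-yl.
- "Dimer unit" D = (2R,3S)-7-methoxy-3-[(TBSO)methyl]-2-U-2,3-dihydro-1-benzofuran-5-yl.

## Route

Step 1
Reactants: 1 5-bromo-2-hydroxy-3-methoxybenzaldehyde
Product: 2 5-bromo-3-methoxy-2-(TBSO)benzaldehyde
Conditions: TBSCl, imidazole, DMF, rt
Reagents that add atoms: tert-butyldimethylsilyl chloride, CC(C)(C)[Si](C)(C)Cl
Why: Standard silylation of a phenol; the silyl ether masks the future ring oxygen through the enolate chemistry and is later removed by fluoride without touching the aryl bromide.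

Step 2
Reactants: 2 5-bromo-3-methoxy-2-(TBSO)benzaldehyde
Product: 4 2-[5-bromo-3-methoxy-2-(TBSO)phenyl]acetaldehyde, via methyl enol ether 3 (not isolated)
Conditions: Ph3P(CH2OMe)Cl, NaHMDS, THF, 0 °C; then 2 M aq. HCl, THF, rt
Reagents that add atoms: (methoxymethyl)triphenylphosphonium chloride, COC[P+](c1ccccc1)(c1ccccc1)c1ccccc1.[Cl-]; water, O
Why: Wittig methoxymethylenation followed by enol ether hydrolysis is the usual one-carbon homologation of an aryl aldehyde to the arylacetaldehyde; an aryl silyl ether should tolerate the salt-free ylide and brief dilute acid.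

Step 3
Reactants: 4 2-[5-bromo-3-methoxy-2-(TBSO)phenyl]acetaldehyde
Product: 5 2-[5-bromo-3-methoxy-2-(TBSO)phenyl]acetic acid
Conditions: NaClO2, NaH2PO4, 2-methylbut-2-ene, t-BuOH/H2O, 0 °C to rt
Reagents that add atoms: sodium chlorite, [Na+].[O-]Cl=O
Why: Pinnick oxidation converts the sensitive arylacetaldehyde to the acid under buffered conditions that spare the silyl ether and the electron-rich ring (hypochlorite is scavenged by the alkene).

Step 4
Reactants: 5 2-[5-bromo-3-methoxy-2-(TBSO)phenyl]acetic acid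
Product: 6 2-[5-bromo-3-methoxy-2-(TBSO)phenyl]acetic pivalic anhydride
Conditions: PivCl (1.05 equiv), Et3N (2.5 equiv), THF, −20 °C; Et3N·HCl filtered off cold under argon; filtrate kept at −20 °C as a stock solution and used the same day
Reagents that add atoms: pivaloyl chloride, CC(C)(C)C(Cl)=O
Why: Mixed-anhydride formation from a triethylammonium carboxylate and a hindered acid chloride; mixed pivalic anhydrides are stable for hours in cold THF, so one batch can be prepared and divided between the two enantiomeric auxiliaries (steps 5 and 13, run in parallel).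

Step 5
Reactants: 6 2-[5-bromo-3-methoxy-2-(TBSO)phenyl]acetic pivalic anhydride; 7 (S)-4-benzyloxazolidin-2-one
Product: 8 (S)-4-benzyl-3-{2-[5-bromo-3-methoxy-2-(TBSO)phenyl]acetyl}oxazolidin-2-one
Conditions: one half of the stock solution of 6 (carries the excess Et3N), 7, LiCl, THF, −20 °C to rt
Reagents that add atoms: none
Why: N-Acylation of an Evans auxiliary by a mixed pivalic anhydride with LiCl/Et3N activation; the hindered pivaloyl carbonyl directs attack to the arylacetyl carbonyl, and pivalate is the leaving group.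

Step 6
Reactants: 9 vanillin (4-hydroxy-3-methoxybenzaldehyde)
Product: 10 3-methoxy-4-(TBSO)benzaldehyde
Conditions: TBSCl, imidazole, DMF, rt
Reagents that add atoms: tert-butyldimethylsilyl chloride, CC(C)(C)[Si](C)(C)Cl
Why: Routine phenol silylation; the free phenol would quench the boron enolate of step 7.

Step 7
Reactants: 8 (S)-4-benzyl-3-{2-[5-bromo-3-methoxy-2-(TBSO)phenyl]acetyl}oxazolidin-2-one; 10 3-methoxy-4-(TBSO)benzaldehyde
Product: 12 (S)-4-benzyl-3-{(2S,3S)-2-[5-bromo-3-methoxy-2-(TBSO)phenyl]-3-hydroxy-3-[3-methoxy-4-(TBSO)phenyl]propanoyl}oxazolidin-2-one, via dibutylboron enolate 11 (not isolated)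
Conditions: Bu2BOTf, iPr2NEt, CH2Cl2, −78 to 0 °C; then 10, −78 to 0 °C; pH 7 buffer, MeOH, 30% H2O2, 0 °C
Reagents that add atoms: none
Why: Evans syn-aldol: the (Z)-boron enolate reacts through a closed chair transition state on the face dictated by the (S)-benzyl auxiliary, fixing the aryl-bearing carbon (the future outer C3) as S in 12, which becomes 3R in the ring; the carbinol centre formed alongside is not needed later.

Step 8
Reactants: 12 aldol adduct of step 7
Product: 13 (1S,2R)-2-[5-bromo-3-methoxy-2-(TBSO)phenyl]-1-[3-methoxy-4-(TBSO)phenyl]propane-1,3-diol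
Conditions: LiBH4, MeOH (1 equiv), THF, 0 °C
Reagents that add atoms: none
Why: Reductive cleavage of the N-acyl oxazolidinone by LiBH4 gives the primary alcohol and returns the auxiliary; the mild hydride avoids retro-aldol and epimerisation of the α-aryl centre and leaves the silyl ethers and the bromide alone.

Step 9
Reactants: 13 (1S,2R)-2-[5-bromo-3-methoxy-2-(TBSO)phenyl]-1-[3-methoxy-4-(TBSO)phenyl]propane-1,3-diol
Product: 14 (1S,2R)-2-(5-bromo-2-hydroxy-3-methoxyphenyl)-1-(4-hydroxy-3-methoxyphenyl)propane-1,3-diol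
Conditions: TBAF, AcOH, THF, 0 °C
Reagents that add atoms: none
Why: Fluoride cleaves both aryl silyl ethers rapidly; the acetic acid buffer keeps the phenols protonated so that no quinone methide forms prematurely under basic conditions.

Step 10
Reactants: 14 (1S,2R)-2-(5-bromo-2-hydroxy-3-methoxyphenyl)-1-(4-hydroxy-3-methoxyphenyl)propane-1,3-diol
Product: 16 [(2S,3R)-5-bromo-2-(4-hydroxy-3-methoxyphenyl)-7-methoxy-2,3-dihydro-1-benzofuran-3-yl]methanol, via para-quinone methide 15 (not isolated)
Conditions: 0.2 M HCl in MeOH, rt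
Reagents that add atoms: none
Why: Protonation of the benzylic hydroxyl at C1 and loss of water, pushed by the para-hydroxyl, give the para-quinone methide 15 (or its O-protonated cation), in which the former carbinol carbon is planar, so both C1 epimers of 14 converge. The ortho phenol oxygen then adds to the exocyclic methide carbon in a 5-exo-trig closure that forms the O1–C2 bond and restores the aromatic ring. The closest known reaction type is the acid-mediated cyclisation of 2-(2-hydroxyaryl)-1-arylpropane-1,3-diols to trans-2-aryl-2,3-dihydrobenzofurans (phenylcoumaran synthesis). The new stereocentre C2 is controlled by C3: addition anti to the hydroxymethyl group is preferred, and because the product can re-ionise through the same quinone methide the mixture should settle on the more stable trans (2S,3R) isomer. The step needs diastereoselectivity at C2 and chemoselectivity between the two hydroxyls. The first is secured by this reversibility, the second by the para-hydroxyl, which lets only the benzylic carbon ionise, and by ring size, since the primary hydroxyl could only close an oxetane. Benzylic methyl ethers formed by methanol capture re-ionise under the same conditions and are funnelled to 16; the bromide is a spectator.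

Step 11
Reactants: 16 [(2S,3R)-5-bromo-2-(4-hydroxy-3-methoxyphenyl)-7-methoxy-2,3-dihydro-1-benzofuran-3-yl]methanol
Product: 17 (2S,3R)-5-bromo-7-methoxy-2-[3-methoxy-4-(TBSO)phenyl]-3-[(TBSO)methyl]-2,3-dihydro-1-benzofuran
Conditions: TBSCl, imidazole, DMF, rt
Reagents that add atoms: tert-butyldimethylsilyl chloride, CC(C)(C)[Si](C)(C)Cl
Why: Silylation of the phenol and the primary alcohol removes both acidic protons before the organolithium step and takes away the free para-hydroxyl that makes C2 labile.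

Step 12
Reactants: 17 (2S,3R)-5-bromo-7-methoxy-2-[3-methoxy-4-(TBSO)phenyl]-3-[(TBSO)methyl]-2,3-dihydro-1-benzofuran
Product: 19 (2S,3R)-7-methoxy-2-[3-methoxy-4-(TBSO)phenyl]-3-[(TBSO)methyl]-2,3-dihydro-1-benzofuran-5-carbaldehyde, via aryllithium 18 (not isolated)
Conditions: n-BuLi, THF, −78 °C; then DMF, −78 to 0 °C; aq. NH4Cl
Reagents that add atoms: N,N-dimethylformamide, CN(C)C=O
Why: Bromine–lithium exchange followed by formylation with DMF (Bouveault reaction); at −78 °C exchange is much faster than deprotonation at the benzylic ring positions.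

Step 13
Reactants: 6 2-[5-bromo-3-methoxy-2-(TBSO)phenyl]acetic pivalic anhydride; 20 (R)-4-benzyloxazolidin-2-one
Product: 21 (R)-4-benzyl-3-{2-[5-bromo-3-methoxy-2-(TBSO)phenyl]acetyl}oxazolidin-2-one
Conditions: second half of the stock solution of 6 (carries the excess Et3N), 20, LiCl, THF, −20 °C to rt
Reagents that add atoms: none
Why: The same mixed-anhydride N-acylation as step 5 with the enantiomeric auxiliary, needed because the inner ring has the opposite absolute configuration to the outer ring.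

Step 14
Reactants: 21 (R)-4-benzyl-3-{2-[5-bromo-3-methoxy-2-(TBSO)phenyl]acetyl}oxazolidin-2-one; 19 (2S,3R)-7-methoxy-2-[3-methoxy-4-(TBSO)phenyl]-3-[(TBSO)methyl]-2,3-dihydro-1-benzofuran-5-carbaldehyde
Product: 23 (R)-4-benzyl-3-{(2R,3R)-2-[5-bromo-3-methoxy-2-(TBSO)phenyl]-3-hydroxy-3-U-propanoyl}oxazolidin-2-one, via dibutylboron enolate 22 (not isolated)
Conditions: Bu2BOTf, iPr2NEt, CH2Cl2, −78 to 0 °C; then 19, −78 to 0 °C; pH 7 buffer, MeOH, 30% H2O2, 0 °C
Reagents that add atoms: none
Why: Evans syn-aldol under control of the (R)-auxiliary sets the future inner C3 in the sense opposite to step 7; the stereocentres of 19 are remote from the formyl group, so reagent control should prevail.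

Step 15
Reactants: 23 aldol adduct of step 14
Product: 24 (1R,2S)-2-[5-bromo-3-methoxy-2-(TBSO)phenyl]-1-U-propane-1,3-diol
Conditions: LiBH4, MeOH (1 equiv), THF, 0 °C
Reagents that add atoms: none
Why: Reductive removal of the auxiliary as in step 8; silyl ethers, the aryl bromide and the dihydrobenzofuran are inert to LiBH4.

Step 16
Reactants: 24 (1R,2S)-2-[5-bromo-3-methoxy-2-(TBSO)phenyl]-1-U-propane-1,3-diol
Product: 25 (1R,2S)-2-(5-bromo-2-hydroxy-3-methoxyphenyl)-1-[(2S,3R)-3-(hydroxymethyl)-2-(4-hydroxy-3-methoxyphenyl)-7-methoxy-2,3-dihydro-1-benzofuran-5-yl]propane-1,3-diol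
Conditions: TBAF, AcOH, THF, 0 °C to rt
Reagents that add atoms: none
Why: Buffered fluoride removes the two aryl silyl ethers and the primary silyl ether, freeing the ortho phenol needed as the nucleophile in step 17.

Step 17
Reactants: 25 pentahydroxy compound of step 16
Product: 27 [(2R,3S)-5-bromo-2-[(2S,3R)-3-(hydroxymethyl)-2-(4-hydroxy-3-methoxyphenyl)-7-methoxy-2,3-dihydro-1-benzofuran-5-yl]-7-methoxy-2,3-dihydro-1-benzofuran-3-yl]methanol, via benzylic cation 26 (not isolated)
Conditions: 0.2 M HCl in MeOH, rt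
Reagents that add atoms: none
Why: Cationic oxa-cyclisation of the same type as step 10: the benzylic hydroxyl para to O1 of the outer ring ionises to the alkoxy-stabilised cation 26, the ortho phenol closes 5-exo, and reversibility should place the aryl group trans to the C3 hydroxymethyl group, giving the (2R,3S) inner ring; any reversible opening of the outer ring returns to trans because its C3 is fixed.

Step 18
Reactants: 27 bis-dihydrobenzofuran triol of step 17
Product: 28 (2R,3S)-5-bromo-7-methoxy-3-[(TBSO)methyl]-2-U-2,3-dihydro-1-benzofuran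
Conditions: TBSCl, imidazole, DMF, rt
Reagents that add atoms: tert-butyldimethylsilyl chloride, CC(C)(C)[Si](C)(C)Cl
Why: Silylation of the phenol and both primary alcohols prepares the bromide for lithiation and again blocks the para-hydroxyl that would labilise the outer C2.

Step 19
Reactants: 29 3-(4-hydroxy-3-methoxyphenyl)propanoic acid
Product: 31 3-[3-methoxy-4-(TBSO)phenyl]propanoic acid, via bis-silyl derivative 30 (not isolated)
Conditions: TBSCl (2.2 equiv), imidazole, DMF, rt; then AcOH, THF/H2O, rt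
Reagents that add atoms: tert-butyldimethylsilyl chloride, CC(C)(C)[Si](C)(C)Cl
Why: Both the phenol and the acid are silylated; the silyl ester hydrolyses in aqueous acetic acid far faster than the aryl silyl ether, leaving the protected acid.

Step 20
Reactants: 31 3-[3-methoxy-4-(TBSO)phenyl]propanoic acid; 7 (S)-4-benzyloxazolidin-2-one
Product: 33 (S)-4-benzyl-3-{3-[3-methoxy-4-(TBSO)phenyl]propanoyl}oxazolidin-2-one, via mixed pivalic anhydride 32 (not isolated)
Conditions: PivCl, Et3N, THF, −20 °C; then 7, LiCl, rt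
Reagents that add atoms: none
Why: Mixed-anhydride N-acylation of the Evans auxiliary, the one-pot form of steps 4 and 5, used here because only one auxiliary is needed.

Step 21
Reactants: 33 (S)-4-benzyl-3-{3-[3-methoxy-4-(TBSO)phenyl]propanoyl}oxazolidin-2-one; 34 tert-butyl bromoacetate
Product: 36 tert-butyl (3R)-4-[(4S)-4-benzyl-2-oxo-1,3-oxazolidin-3-yl]-3-{[3-methoxy-4-(TBSO)phenyl]methyl}-4-oxobutanoate, via sodium enolate 35 (not isolated)
Conditions: NaHMDS, THF, −78 °C; then 34, −78 to −40 °C
Reagents that add atoms: none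
Why: Evans alkylation: the chelated (Z)-sodium enolate is attacked by the reactive α-halo ester on the face opposite the auxiliary benzyl group, setting the benzyl-bearing carbon (the future C4 of the tetrahydrofuran) as R.

Step 22
Reactants: 36 alkylated imide of step 21
Product: 37 tert-butyl (3R)-4-hydroxy-3-{[3-methoxy-4-(TBSO)phenyl]methyl}butanoate
Conditions: LiBH4, MeOH (1 equiv), THF, 0 °C
Reagents that add atoms: none
Why: LiBH4 reduces the activated imide carbonyl chemoselectively in the presence of the hindered tert-butyl ester and releases the auxiliary.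

Step 23
Reactants: 37 tert-butyl (3R)-4-hydroxy-3-{[3-methoxy-4-(TBSO)phenyl]methyl}butanoate
Product: 38 (4R)-4-{[3-methoxy-4-(TBSO)phenyl]methyl}oxolan-2-one
Conditions: CF3CO2H, CH2Cl2, 0 °C to rt
Reagents that add atoms: none
Why: Acid cleaves the tert-butyl ester with loss of isobutene and the γ-hydroxy acid lactonises spontaneously; an aryl silyl ether should withstand brief treatment with this acid in a non-nucleophilic solvent.

Step 24
Reactants: 38 (4R)-4-{[3-methoxy-4-(TBSO)phenyl]methyl}oxolan-2-one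
Product: 40 (3S,4R)-3-(hydroxymethyl)-4-{[3-methoxy-4-(TBSO)phenyl]methyl}oxolan-2-one, via lithium enolate 39 (not isolated)
Conditions: LDA, THF, −78 °C; then CH2O (gas, from cracked paraformaldehyde), −78 to −40 °C; aq. NH4Cl
Reagents that add atoms: formaldehyde, C=O
Why: Aldol hydroxymethylation of a lactone enolate; the electrophile enters trans to the C4 benzyl group, as in the classical α-functionalisation of β-benzylbutyrolactones.

Step 25
Reactants: 40 (3S,4R)-3-(hydroxymethyl)-4-{[3-methoxy-4-(TBSO)phenyl]methyl}oxolan-2-one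
Product: 41 (3S,4R)-3-[(TBSO)methyl]-4-{[3-methoxy-4-(TBSO)phenyl]methyl}oxolan-2-one
Conditions: TBSCl, imidazole, DMF, rt
Reagents that add atoms: tert-butyldimethylsilyl chloride, CC(C)(C)[Si](C)(C)Cl
Why: Protection of the primary alcohol before the enolate and aryllithium steps; silyloxide is a poor leaving group, which limits β-elimination in step 26.

Step 26
Reactants: 41 (3S,4R)-3-[(TBSO)methyl]-4-{[3-methoxy-4-(TBSO)phenyl]methyl}oxolan-2-one
Product: 43 (3R,4R)-3-[(TBSO)methyl]-4-{[3-methoxy-4-(TBSO)phenyl]methyl}oxolan-2-one, via lithium enolate 42 (not isolated)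
Conditions: LDA, THF, −78 °C; then 2,6-di-tert-butyl-4-methylphenol, THF, −78 °C; aq. NH4Cl
Reagents that add atoms: none
Why: Kinetic protonation of a β-substituted butyrolactone enolate: the bulky phenol delivers the proton to the face opposite the C4 benzyl group, so the silyloxymethyl group ends cis to it (3R), the same principle that converts trans-2,3-disubstituted butyrolactones into their cis epimers.

Step 27
Reactants: 28 (2R,3S)-5-bromo-7-methoxy-3-[(TBSO)methyl]-2-U-2,3-dihydro-1-benzofuran; 43 (3R,4R)-3-[(TBSO)methyl]-4-{[3-methoxy-4-(TBSO)phenyl]methyl}oxolan-2-one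
Product: 45 (3R,4R)-2-D-3-[(TBSO)methyl]-4-{[3-methoxy-4-(TBSO)phenyl]methyl}oxolan-2-ol (anomers), via aryllithium 44 (not isolated)
Conditions: n-BuLi, THF, −78 °C; then 43 (1.5 equiv), −78 °C; aq. NH4Cl
Reagents that add atoms: none
Why: Bromine–lithium exchange and addition of the aryllithium to a γ-lactone, which should stop at the lithium hemiketal at −78 °C, as in C-aryl glycoside synthesis; the cheaper lactone is used in excess.

Step 28
Reactants: 45 lactol of step 27
Product: 47 (2R,3R,4R)-2-D-3-[(TBSO)methyl]-4-{[3-methoxy-4-(TBSO)phenyl]methyl}oxolane, via oxocarbenium ion 46 (not isolated)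
Conditions: Et3SiH, BF3·OEt2, CH2Cl2, −78 °C
Reagents that add atoms: none
Why: Reductive deoxygenation of a lactol: the Lewis acid ionises the hemiketal to the 2-aryl oxocarbenium ion 46, and the silane attacks the face anti to the cis C3 and C4 substituents, placing the aryl group cis to both (2R); the low temperature is chosen so that the tertiary hemiketal ionises while the benzylic ethers of the dihydrobenzofurans do not.

Step 29
Reactants: 47 pentakis-silyl ether of step 28
Product: 48 target, [(2R,3R,4R)-2-{(2R,3S)-3-(hydroxymethyl)-2-[(2S,3R)-3-(hydroxymethyl)-2-(4-hydroxy-3-methoxyphenyl)-7-methoxy-2,3-dihydro-1-benzofuran-5-yl]-7-methoxy-2,3-dihydro-1-benzofuran-5-yl}-4-[(4-hydroxy-3-methoxyphenyl)methyl]oxolan-3-yl]methanol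
Conditions: TBAF, AcOH, THF, 0 °C to rt
Reagents that add atoms: none
Why: Buffered fluoride cleaves all five silyl ethers without acid, so neither the dihydrobenzofurans nor the kinetically formed all-cis tetrahydrofuran can re-ionise and epimerise.

## Compound list

1 | 5-bromo-2-hydroxy-3-methoxybenzaldehyde | COc1cc(Br)cc(C=O)c1O | starting material
2 | 5-bromo-3-methoxy-2-(TBSO)benzaldehyde | COc1cc(Br)cc(C=O)c1O[Si](C)(C)C(C)(C)C | intermediate
3 | 1-bromo-3-methoxy-5-(2-methoxyethenyl)-4-(TBSO)benzene, E/Z mixture | COC=Cc1cc(Br)cc(OC)c1O[Si](C)(C)C(C)(C)C | intermediate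
4 | 2-[5-bromo-3-methoxy-2-(TBSO)phenyl]acetaldehyde | O=CCc1cc(Br)cc(OC)c1O[Si](C)(C)C(C)(C)C | intermediate
5 | 2-[5-bromo-3-methoxy-2-(TBSO)phenyl]acetic acid | OC(=O)Cc1cc(Br)cc(OC)c1O[Si](C)(C)C(C)(C)C | intermediate
6 | 2-[5-bromo-3-methoxy-2-(TBSO)phenyl]acetic pivalic anhydride | CC(C)(C)C(=O)OC(=O)Cc1cc(Br)cc(OC)c1O[Si](C)(C)C(C)(C)C | intermediate
7 | (S)-4-benzyloxazolidin-2-one | O=C1N[C@@H](Cc2ccccc2)CO1 | starting material
8 | (S)-4-benzyl-3-{2-[5-bromo-3-methoxy-2-(TBSO)phenyl]acetyl}oxazolidin-2-one | O=C(Cc1cc(Br)cc(OC)c1O[Si](C)(C)C(C)(C)C)N1[C@@H](Cc2ccccc2)COC1=O | intermediate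
9 | vanillin (4-hydroxy-3-methoxybenzaldehyde) | COc1cc(C=O)ccc1O | starting material
10 | 3-methoxy-4-(TBSO)benzaldehyde | COc1cc(C=O)ccc1O[Si](C)(C)C(C)(C)C | intermediate
11 | (Z)-dibutylboron enolate of 8 | CCCCB(CCCC)O/C(=C\c1cc(Br)cc(OC)c1O[Si](C)(C)C(C)(C)C)N1[C@@H](Cc2ccccc2)COC1=O | intermediate
12 | (S)-4-benzyl-3-{(2S,3S)-2-[5-bromo-3-methoxy-2-(TBSO)phenyl]-3-hydroxy-3-[3-methoxy-4-(TBSO)phenyl]propanoyl}oxazolidin-2-one | O=C([C@@H](c1cc(Br)cc(OC)c1O[Si](C)(C)C(C)(C)C)[C@H](O)c1ccc(O[Si](C)(C)C(C)(C)C)c(OC)c1)N1[C@@H](Cc2ccccc2)COC1=O | intermediate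
13 | (1S,2R)-2-[5-bromo-3-methoxy-2-(TBSO)phenyl]-1-[3-methoxy-4-(TBSO)phenyl]propane-1,3-diol | OC[C@@H](c1cc(Br)cc(OC)c1O[Si](C)(C)C(C)(C)C)[C@H](O)c1ccc(O[Si](C)(C)C(C)(C)C)c(OC)c1 | intermediate
14 | (1S,2R)-2-(5-bromo-2-hydroxy-3-methoxyphenyl)-1-(4-hydroxy-3-methoxyphenyl)propane-1,3-diol | OC[C@@H](c1cc(Br)cc(OC)c1O)[C@H](O)c1ccc(O)c(OC)c1 | intermediate
15 | para-quinone methide, 4-[(2R)-2-(5-bromo-2-hydroxy-3-methoxyphenyl)-3-hydroxypropylidene]-2-methoxycyclohexa-2,5-dien-1-one | OC[C@@H](c1cc(Br)cc(OC)c1O)C=C1C=CC(=O)C(OC)=C1 | intermediate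
16 | [(2S,3R)-5-bromo-2-(4-hydroxy-3-methoxyphenyl)-7-methoxy-2,3-dihydro-1-benzofuran-3-yl]methanol | Brc1cc(OC)c2c(c1)[C@H](CO)[C@@H](c1ccc(O)c(OC)c1)O2 | intermediate
17 | (2S,3R)-5-bromo-7-methoxy-2-[3-methoxy-4-(TBSO)phenyl]-3-[(TBSO)methyl]-2,3-dihydro-1-benzofuran | Brc1cc(OC)c2c(c1)[C@H](CO[Si](C)(C)C(C)(C)C)[C@@H](c1ccc(O[Si](C)(C)C(C)(C)C)c(OC)c1)O2 | intermediate
18 | 5-lithio derivative of 17 (aryllithium) | [Li]c1cc(OC)c2c(c1)[C@H](CO[Si](C)(C)C(C)(C)C)[C@@H](c1ccc(O[Si](C)(C)C(C)(C)C)c(OC)c1)O2 | intermediate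
19 | (2S,3R)-7-methoxy-2-[3-methoxy-4-(TBSO)phenyl]-3-[(TBSO)methyl]-2,3-dihydro-1-benzofuran-5-carbaldehyde | O=Cc1cc(OC)c2c(c1)[C@H](CO[Si](C)(C)C(C)(C)C)[C@@H](c1ccc(O[Si](C)(C)C(C)(C)C)c(OC)c1)O2 | intermediate
20 | (R)-4-benzyloxazolidin-2-one | O=C1N[C@H](Cc2ccccc2)CO1 | starting material
21 | (R)-4-benzyl-3-{2-[5-bromo-3-methoxy-2-(TBSO)phenyl]acetyl}oxazolidin-2-one | O=C(Cc1cc(Br)cc(OC)c1O[Si](C)(C)C(C)(C)C)N1[C@H](Cc2ccccc2)COC1=O | intermediate
22 | (Z)-dibutylboron enolate of 21 | CCCCB(CCCC)O/C(=C\c1cc(Br)cc(OC)c1O[Si](C)(C)C(C)(C)C)N1[C@H](Cc2ccccc2)COC1=O | intermediate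
23 | (R)-4-benzyl-3-{(2R,3R)-2-[5-bromo-3-methoxy-2-(TBSO)phenyl]-3-hydroxy-3-U-propanoyl}oxazolidin-2-one | O=C([C@H](c1cc(Br)cc(OC)c1O[Si](C)(C)C(C)(C)C)[C@@H](O)c1cc(OC)c2c(c1)[C@H](CO[Si](C)(C)C(C)(C)C)[C@@H](c1ccc(O[Si](C)(C)C(C)(C)C)c(OC)c1)O2)N1[C@H](Cc2ccccc2)COC1=O | intermediate
24 | (1R,2S)-2-[5-bromo-3-methoxy-2-(TBSO)phenyl]-1-U-propane-1,3-diol | OC[C@H](c1cc(Br)cc(OC)c1O[Si](C)(C)C(C)(C)C)[C@@H](O)c1cc(OC)c2c(c1)[C@H](CO[Si](C)(C)C(C)(C)C)[C@@H](c1ccc(O[Si](C)(C)C(C)(C)C)c(OC)c1)O2 | intermediate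
25 | (1R,2S)-2-(5-bromo-2-hydroxy-3-methoxyphenyl)-1-[(2S,3R)-3-(hydroxymethyl)-2-(4-hydroxy-3-methoxyphenyl)-7-methoxy-2,3-dihydro-1-benzofuran-5-yl]propane-1,3-diol | OC[C@H](c1cc(Br)cc(OC)c1O)[C@@H](O)c1cc(OC)c2c(c1)[C@H](CO)[C@@H](c1ccc(O)c(OC)c1)O2 | intermediate
26 | benzylic cation from 25 (positive carbon at C1 of the propane chain, para to O1 of the outer ring; C2 of the chain S) | OC[C@H](c1cc(Br)cc(OC)c1O)[CH+]c1cc(OC)c2c(c1)[C@H](CO)[C@@H](c1ccc(O)c(OC)c1)O2 | intermediate
27 | [(2R,3S)-5-bromo-2-[(2S,3R)-3-(hydroxymethyl)-2-(4-hydroxy-3-methoxyphenyl)-7-methoxy-2,3-dihydro-1-benzofuran-5-yl]-7-methoxy-2,3-dihydro-1-benzofuran-3-yl]methanol | Brc1cc(OC)c2c(c1)[C@@H](CO)[C@H](c1cc(OC)c3c(c1)[C@H](CO)[C@@H](c1ccc(O)c(OC)c1)O3)O2 | intermediate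
28 | (2R,3S)-5-bromo-7-methoxy-3-[(TBSO)methyl]-2-U-2,3-dihydro-1-benzofuran (tris-TBS ether of 27) | Brc1cc(OC)c2c(c1)[C@@H](CO[Si](C)(C)C(C)(C)C)[C@H](c1cc(OC)c3c(c1)[C@H](CO[Si](C)(C)C(C)(C)C)[C@@H](c1ccc(O[Si](C)(C)C(C)(C)C)c(OC)c1)O3)O2 | intermediate
29 | 3-(4-hydroxy-3-methoxyphenyl)propanoic acid | COc1cc(CCC(O)=O)ccc1O | starting material
30 | tert-butyldimethylsilyl 3-[3-methoxy-4-(TBSO)phenyl]propanoate | COc1cc(CCC(=O)O[Si](C)(C)C(C)(C)C)ccc1O[Si](C)(C)C(C)(C)C | intermediate
31 | 3-[3-methoxy-4-(TBSO)phenyl]propanoic acid | COc1cc(CCC(O)=O)ccc1O[Si](C)(C)C(C)(C)C | intermediate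
32 | 3-[3-methoxy-4-(TBSO)phenyl]propanoic pivalic anhydride | COc1cc(CCC(=O)OC(=O)C(C)(C)C)ccc1O[Si](C)(C)C(C)(C)C | intermediate
33 | (S)-4-benzyl-3-{3-[3-methoxy-4-(TBSO)phenyl]propanoyl}oxazolidin-2-one | COc1cc(CCC(=O)N2[C@@H](Cc3ccccc3)COC2=O)ccc1O[Si](C)(C)C(C)(C)C | intermediate
34 | tert-butyl bromoacetate | CC(C)(C)OC(=O)CBr | starting material
35 | (Z)-sodium enolate of 33 | [Na]O/C(=C\Cc1ccc(O[Si](C)(C)C(C)(C)C)c(OC)c1)N1[C@@H](Cc2ccccc2)COC1=O | intermediate
36 | tert-butyl (3R)-4-[(4S)-4-benzyl-2-oxo-1,3-oxazolidin-3-yl]-3-{[3-methoxy-4-(TBSO)phenyl]methyl}-4-oxobutanoate | CC(C)(C)OC(=O)C[C@@H](Cc1ccc(O[Si](C)(C)C(C)(C)C)c(OC)c1)C(=O)N1[C@@H](Cc2ccccc2)COC1=O | intermediate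
37 | tert-butyl (3R)-4-hydroxy-3-{[3-methoxy-4-(TBSO)phenyl]methyl}butanoate | CC(C)(C)OC(=O)C[C@@H](Cc1ccc(O[Si](C)(C)C(C)(C)C)c(OC)c1)CO | intermediate
38 | (4R)-4-{[3-methoxy-4-(TBSO)phenyl]methyl}oxolan-2-one | O=C1C[C@@H](Cc2ccc(O[Si](C)(C)C(C)(C)C)c(OC)c2)CO1 | intermediate
39 | lithium enolate of 38 | [Li]OC1=C[C@@H](Cc2ccc(O[Si](C)(C)C(C)(C)C)c(OC)c2)CO1 | intermediate
40 | (3S,4R)-3-(hydroxymethyl)-4-{[3-methoxy-4-(TBSO)phenyl]methyl}oxolan-2-one (trans) | O=C1OC[C@H](Cc2ccc(O[Si](C)(C)C(C)(C)C)c(OC)c2)[C@H]1CO | intermediate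
41 | (3S,4R)-3-[(TBSO)methyl]-4-{[3-methoxy-4-(TBSO)phenyl]methyl}oxolan-2-one (trans) | O=C1OC[C@H](Cc2ccc(O[Si](C)(C)C(C)(C)C)c(OC)c2)[C@H]1CO[Si](C)(C)C(C)(C)C | intermediate
42 | lithium enolate of 41 | [Li]OC1=C(CO[Si](C)(C)C(C)(C)C)[C@@H](Cc2ccc(O[Si](C)(C)C(C)(C)C)c(OC)c2)CO1 | intermediate
43 | (3R,4R)-3-[(TBSO)methyl]-4-{[3-methoxy-4-(TBSO)phenyl]methyl}oxolan-2-one (cis) | O=C1OC[C@H](Cc2ccc(O[Si](C)(C)C(C)(C)C)c(OC)c2)[C@@H]1CO[Si](C)(C)C(C)(C)C | intermediate
44 | 5-lithio derivative of 28 (aryllithium) | [Li]c1cc(OC)c2c(c1)[C@@H](CO[Si](C)(C)C(C)(C)C)[C@H](c1cc(OC)c3c(c1)[C@H](CO[Si](C)(C)C(C)(C)C)[C@@H](c1ccc(O[Si](C)(C)C(C)(C)C)c(OC)c1)O3)O2 | intermediate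
45 | (3R,4R)-2-D-3-[(TBSO)methyl]-4-{[3-methoxy-4-(TBSO)phenyl]methyl}oxolan-2-ol, mixture of anomers | OC1(c2cc(OC)c3c(c2)[C@@H](CO[Si](C)(C)C(C)(C)C)[C@H](c2cc(OC)c4c(c2)[C@H](CO[Si](C)(C)C(C)(C)C)[C@@H](c2ccc(O[Si](C)(C)C(C)(C)C)c(OC)c2)O4)O3)OC[C@H](Cc2ccc(O[Si](C)(C)C(C)(C)C)c(OC)c2)[C@@H]1CO[Si](C)(C)C(C)(C)C | intermediate
46 | cyclic 2-aryl oxocarbenium ion from 45 (3,4-cis) | [O+]1=C(c2cc(OC)c3c(c2)[C@@H](CO[Si](C)(C)C(C)(C)C)[C@H](c2cc(OC)c4c(c2)[C@H](CO[Si](C)(C)C(C)(C)C)[C@@H](c2ccc(O[Si](C)(C)C(C)(C)C)c(OC)c2)O4)O3)[C@@H](CO[Si](C)(C)C(C)(C)C)[C@@H](Cc2ccc(O[Si](C)(C)C(C)(C)C)c(OC)c2)C1 | intermediate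
47 | (2R,3R,4R)-2-D-3-[(TBSO)methyl]-4-{[3-methoxy-4-(TBSO)phenyl]methyl}oxolane (pentakis-TBS ether of the target, all-cis) | COc1cc(C[C@H]2CO[C@@H](c3cc(OC)c4c(c3)[C@@H](CO[Si](C)(C)C(C)(C)C)[C@H](c3cc(OC)c5c(c3)[C@H](CO[Si](C)(C)C(C)(C)C)[C@@H](c3ccc(O[Si](C)(C)C(C)(C)C)c(OC)c3)O5)O4)[C@H]2CO[Si](C)(C)C(C)(C)C)ccc1O[Si](C)(C)C(C)(C)C | intermediate
48 | target CNP0395728.1, [(2R,3R,4R)-2-{(2R,3S)-3-(hydroxymethyl)-2-[(2S,3R)-3-(hydroxymethyl)-2-(4-hydroxy-3-methoxyphenyl)-7-methoxy-2,3-dihydro-1-benzofuran-5-yl]-7-methoxy-2,3-dihydro-1-benzofuran-5-yl}-4-[(4-hydroxy-3-methoxyphenyl)methyl]oxolan-3-yl]methanol | COc1cc(C[C@H]2CO[C@@H](c3cc(OC)c4c(c3)[C@@H](CO)[C@H](c3cc(OC)c5c(c3)[C@H](CO)[C@@H](c3ccc(O)c(OC)c3)O5)O4)[C@H]2CO)ccc1O | target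

## Step count and least certain steps

Total: 29 steps. Longest linear sequence: 19 steps (steps 1–5, 7–12, 14–18, 27–29); the lactone branch (steps 19–26) joins at step 27.

**Step 10 (key step).** The most likely failures are fragmentation of the ionised 1,3-diol with loss of the hydroxymethyl carbon as formaldehyde (retro-Prins, giving a stilbene), stalling at the benzylic methyl ether, and intermolecular capture of the quinone methide by a second phenol. All three arise because the cation or quinone methide is long-lived in acidic methanol.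
Fallback, from diol 13, returning at 16:
- Both hydroxyls are acetylated (Ac2O, pyridine) to (1S,2R)-2-[5-bromo-3-methoxy-2-(TBSO)phenyl]-1-[3-methoxy-4-(TBSO)phenyl]propane-1,3-diyl diacetate F1.
- TBAF in THF then strips both aryl silyl ethers. The para-phenoxide expels the benzylic acetate by 1,6-elimination, and the ortho-phenoxide adds to the quinone methide under basic, non-ionising conditions with the primary hydroxyl masked. This should give [(2S,3R)-5-bromo-2-(4-hydroxy-3-methoxyphenyl)-7-methoxy-2,3-dihydro-1-benzofuran-3-yl]methyl acetate F2.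
- Methanolysis (K2CO3, MeOH) rejoins the route at 16.

**Step 26.** Facial selectivity in protonating enolate 42 may be incomplete, since a proton is a small electrophile, and the enolate may lose silyloxide by β-elimination to an α-methylene lactone.
Fallback, from lactone 38, returning at 43:
- Formylation (LDA, then 2,2,2-trifluoroethyl formate) gives (4R)-3-(hydroxymethylidene)-4-{[3-methoxy-4-(TBSO)phenyl]methyl}oxolan-2-one F3.
- Silylation (TBSCl, imidazole) gives the enol silyl ether (4R)-3-[(TBSO)methylidene]-4-{[3-methoxy-4-(TBSO)phenyl]methyl}oxolan-2-one F4.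
- Hydrogenation over rhodium on alumina (Rh/Al2O3) adds hydrogen to the face opposite the benzyl group and gives the cis-lactone 43 directly.

**Step 27.** Aryllithium 44 may act as a base towards the enolisable lactone 43. Proton transfer would waste the advanced fragment as the debrominated arene and epimerise the lactone, and a second addition to the ring-opened ketone is also possible.
Fallback (reversed polarity), from bromide 28 and lactone 38, returning at 48:
- Bromide 28 is formylated (n-BuLi, then DMF) to (2R,3S)-7-methoxy-3-[(TBSO)methyl]-2-U-2,3-dihydro-1-benzofuran-5-carbaldehyde F5.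
- Lithium enolate 39 of lactone 38 adds to it, trans to the benzyl group, giving (3S,4R)-3-[hydroxy(D)methyl]-4-{[3-methoxy-4-(TBSO)phenyl]methyl}oxolan-2-one F6 (carbinol epimers).
- LiBH4 opens the lactone to (2R,3R)-2-[hydroxy(D)methyl]-3-{[3-methoxy-4-(TBSO)phenyl]methyl}butane-1,4-diol F7.
- MnO2 oxidises only the benzylic carbinol. The ketone closes onto the hydroxymethyl group of the benzyl-bearing carbon to give the lactol (3R,4R)-2-D-3-(hydroxymethyl)-4-{[3-methoxy-4-(TBSO)phenyl]methyl}oxolan-2-ol F8. Because the ring has switched, the hydroxymethyl group derived from the old lactone carbonyl is now cis to the benzyl group.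
- Et3SiH and BF3·OEt2 at −78 °C give [(2R,3R,4R)-2-D-4-{[3-methoxy-4-(TBSO)phenyl]methyl}oxolan-3-yl]methanol F9.
- Buffered TBAF then leads to 48.

**Step 28.** The Lewis acid may also ionise the benzylic C2–O bonds of the dihydrobenzofurans, which would then be reduced by the silane, or the oxocarbenium ion may equilibrate through its enol ether and lose the C3 configuration before hydride arrives.
Fallback, from lactol 45, returning at 47:
- Dehydration under basic conditions ((CF3CO)2O, Et3N, CH2Cl2) gives the 4,5-dihydrofuran (3R)-5-D-4-[(TBSO)methyl]-3-{[3-methoxy-4-(TBSO)phenyl]methyl}-2,3-dihydrofuran F10.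
- Hydrogenation over palladium on carbon (Pd/C) in ethyl acetate buffered with Et3N adds both hydrogens from the face opposite the benzyl group, setting C2 and C3 together and giving 47 without any Lewis acid.

## Further compounds

F1 | step 10 | (1S,2R)-2-[5-bromo-3-methoxy-2-(TBSO)phenyl]-1-[3-methoxy-4-(TBSO)phenyl]propane-1,3-diyl diacetate | CC(=O)OC[C@@H](c1cc(Br)cc(OC)c1O[Si](C)(C)C(C)(C)C)[C@H](OC(C)=O)c1ccc(O[Si](C)(C)C(C)(C)C)c(OC)c1
F2 | step 10 | [(2S,3R)-5-bromo-2-(4-hydroxy-3-methoxyphenyl)-7-methoxy-2,3-dihydro-1-benzofuran-3-yl]methyl acetate | Brc1cc(OC)c2c(c1)[C@H](COC(C)=O)[C@@H](c1ccc(O)c(OC)c1)O2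
F3 | step 26 | (4R)-3-(hydroxymethylidene)-4-{[3-methoxy-4-(TBSO)phenyl]methyl}oxolan-2-one | O=C1OC[C@H](Cc2ccc(O[Si](C)(C)C(C)(C)C)c(OC)c2)C1=CO
F4 | step 26 | (4R)-3-[(TBSO)methylidene]-4-{[3-methoxy-4-(TBSO)phenyl]methyl}oxolan-2-one | O=C1OC[C@H](Cc2ccc(O[Si](C)(C)C(C)(C)C)c(OC)c2)C1=CO[Si](C)(C)C(C)(C)C
F5 | step 27 | (2R,3S)-7-methoxy-3-[(TBSO)methyl]-2-U-2,3-dihydro-1-benzofuran-5-carbaldehyde | O=Cc1cc(OC)c2c(c1)[C@@H](CO[Si](C)(C)C(C)(C)C)[C@H](c1cc(OC)c3c(c1)[C@H](CO[Si](C)(C)C(C)(C)C)[C@@H](c1ccc(O[Si](C)(C)C(C)(C)C)c(OC)c1)O3)O2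
F6 | step 27 | (3S,4R)-3-[hydroxy(D)methyl]-4-{[3-methoxy-4-(TBSO)phenyl]methyl}oxolan-2-one, carbinol epimers | O=C1OC[C@H](Cc2ccc(O[Si](C)(C)C(C)(C)C)c(OC)c2)[C@H]1C(O)c1cc(OC)c2c(c1)[C@@H](CO[Si](C)(C)C(C)(C)C)[C@H](c1cc(OC)c3c(c1)[C@H](CO[Si](C)(C)C(C)(C)C)[C@@H](c1ccc(O[Si](C)(C)C(C)(C)C)c(OC)c1)O3)O2
F7 | step 27 | (2R,3R)-2-[hydroxy(D)methyl]-3-{[3-methoxy-4-(TBSO)phenyl]methyl}butane-1,4-diol, carbinol epimers | OC[C@H](C(O)c1cc(OC)c2c(c1)[C@@H](CO[Si](C)(C)C(C)(C)C)[C@H](c1cc(OC)c3c(c1)[C@H](CO[Si](C)(C)C(C)(C)C)[C@@H](c1ccc(O[Si](C)(C)C(C)(C)C)c(OC)c1)O3)O2)[C@@H](Cc1ccc(O[Si](C)(C)C(C)(C)C)c(OC)c1)CO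
F8 | step 27 | (3R,4R)-2-D-3-(hydroxymethyl)-4-{[3-methoxy-4-(TBSO)phenyl]methyl}oxolan-2-ol, anomers | OC[C@H]1[C@@H](Cc2ccc(O[Si](C)(C)C(C)(C)C)c(OC)c2)COC1(O)c1cc(OC)c2c(c1)[C@@H](CO[Si](C)(C)C(C)(C)C)[C@H](c1cc(OC)c3c(c1)[C@H](CO[Si](C)(C)C(C)(C)C)[C@@H](c1ccc(O[Si](C)(C)C(C)(C)C)c(OC)c1)O3)O2
F9 | step 27 | [(2R,3R,4R)-2-D-4-{[3-methoxy-4-(TBSO)phenyl]methyl}oxolan-3-yl]methanol | COc1cc(C[C@H]2CO[C@@H](c3cc(OC)c4c(c3)[C@@H](CO[Si](C)(C)C(C)(C)C)[C@H](c3cc(OC)c5c(c3)[C@H](CO[Si](C)(C)C(C)(C)C)[C@@H](c3ccc(O[Si](C)(C)C(C)(C)C)c(OC)c3)O5)O4)[C@H]2CO)ccc1O[Si](C)(C)C(C)(C)C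
F10 | step 28 | (3R)-5-D-4-[(TBSO)methyl]-3-{[3-methoxy-4-(TBSO)phenyl]methyl}-2,3-dihydrofuran | CC(C)(C)[Si](C)(C)OCC1=C(c2cc(OC)c3c(c2)[C@@H](CO[Si](C)(C)C(C)(C)C)[C@H](c2cc(OC)c4c(c2)[C@H](CO[Si](C)(C)C(C)(C)C)[C@@H](c2ccc(O[Si](C)(C)C(C)(C)C)c(OC)c2)O4)O3)OC[C@@H]1Cc1ccc(O[Si](C)(C)C(C)(C)C)c(OC)c1
A1 | alternative 1 | (2R,3S)-5-bromo-7-methoxy-3-[(TBSO)methyl]-2-U-2,3-dihydro-1-benzofuran (identical with 28) | Brc1cc(OC)c2c(c1)[C@@H](CO[Si](C)(C)C(C)(C)C)[C@H](c1cc(OC)c3c(c1)[C@H](CO[Si](C)(C)C(C)(C)C)[C@@H](c1ccc(O[Si](C)(C)C(C)(C)C)c(OC)c1)O3)O2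
A2 | alternative 1 | 1-(U-methyl)thiolan-1-ium triflate | C1CC[S+](C1)Cc1cc(OC)c2c(c1)[C@H](CO[Si](C)(C)C(C)(C)C)[C@@H](c1ccc(O[Si](C)(C)C(C)(C)C)c(OC)c1)O2.[O-]S(=O)(=O)C(F)(F)F
A3 | alternative 1 | 4-bromo-2-methoxy-6-[1-(4-methylbenzenesulfonyl)-2-(TBSO)ethyl]phenol, racemic | Cc1ccc(cc1)S(=O)(=O)C(CO[Si](C)(C)C(C)(C)C)c1cc(Br)cc(OC)c1O
A4 | alternative 2 | 2-{(2R,3S)-7-methoxy-3-{[(2,2,6,6-tetramethylpiperidin-1-yl)oxy]methyl}-2-U-2,3-dihydro-1-benzofuran-5-yl}-1,3-dioxolane | O1CCOC1c3cc(OC)c4c(c3)[C@@H](CON1C(C)(C)CCCC1(C)C)[C@H](c3cc(OC)c5c(c3)[C@H](CO[Si](C)(C)C(C)(C)C)[C@@H](c3ccc(O[Si](C)(C)C(C)(C)C)c(OC)c3)O5)O4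
A5 | alternative 2 | 2-{3-iodo-5-methoxy-4-[(1R)-1-U-prop-2-enyloxy]phenyl}-1,3-dioxolane | O1CCOC1c1cc(OC)c(O[C@H](C=C)c2cc(OC)c3c(c2)[C@H](CO[Si](C)(C)C(C)(C)C)[C@@H](c2ccc(O[Si](C)(C)C(C)(C)C)c(OC)c2)O3)c(I)c1
A6 | alternative 3 | methyl (2S,3S)-5-bromo-7-methoxy-2-[3-methoxy-4-(TBSO)phenyl]-2,3-dihydro-1-benzofuran-3-carboxylate (trans) | Brc1cc(OC)c2c(c1)[C@H](C(=O)OC)[C@@H](c1ccc(O[Si](C)(C)C(C)(C)C)c(OC)c1)O2
A7 | alternative 3 | methyl 2-{5-bromo-3-methoxy-2-{[3-methoxy-4-(TBSO)phenyl]methoxy}phenyl}-2-diazoacetate | COC(=O)C(=[N+]=[N-])c1cc(Br)cc(OC)c1OCc1ccc(O[Si](C)(C)C(C)(C)C)c(OC)c1
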